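**Plan**

- Retrosynthesis: the acid and the 7-OH are closed to a lactone whose carbonyl comes from a primary alcohol. Ring C is cut at O1–C2 and C3–C4 (o-hydroxyaryl ynone from a salicylaldehyde and 4-ethynylanisole) and at C4–C4a (ortho-formylation). Ring A is cut at C8a–C8, C7–C6 and C8a–C4a into 3-ethoxycyclobutenone and a chiral siloxyalkyne, which is traced back to 3-phenylglutaric anhydride.
- Enabling feature: ring A is a benzene with oxygen on C5, C7 and C8a and the chiral chain on C8, between C7 and C8a. A ketene carbonyl supplies C8a–OH, the two alkyne carbons of a siloxyalkyne supply C7–O and C8 with its chain, and C3 of a 3-alkoxycyclobutenone supplies C5–O.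
- Forward order: the side chain is made first, ring A is built around it by benzannulation, then C4 is added (formyl), then C3/C2 with ring B (acetylide), then ring C is closed 6-endo. A temporary lactone ring on O7/C8 carries the acid through ether cleavage and is opened last.
- Stereochemistry: the single stereocentre comes from catalytic enantioselective methanolysis of the meso anhydride. Later steps change only its substituents (descriptor changes are formal) and never make it acidic or ionisable.
- Abbreviations: TBS = tert-butyldimethylsilyl, TIPS = triisopropylsilyl.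

Key step: step 6

Assumption: the quinidine-derived sulfonamide catalyst of step 1 is taken to give the (S)-hemiester; if its sense of induction is opposite, the quinine-derived pseudoenantiomer replaces it and nothing else changes.

**Route**

Step 1
Reactants: 1 3-phenylglutaric anhydride
Product: 2 (3S)-5-methoxy-5-oxo-3-phenylpentanoic acid
Conditions: MeOH (10 equiv), N-(9-deoxy-epi-quinidin-9-yl)-3,5-bis(trifluoromethyl)benzenesulfonamide (10 mol %), MTBE, −20 °C
Reagents that add atoms: methanol, CO
Why: Bifunctional cinchona-alkaloid catalysis of anhydride alcoholysis (the quinuclidine activates methanol, the sulfonamide N–H activates one enantiotopic carbonyl) is an established desymmetrisation of 3-substituted glutaric anhydrides and sets the only stereocentre of the route.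

Step 2
Reactants: 2 (3S)-5-methoxy-5-oxo-3-phenylpentanoic acid
Product: 3 methyl (3S)-5-hydroxy-3-phenylpentanoate
Conditions: BH3·SMe2 (1.3 equiv), THF, 0 °C → rt; MeOH quench; used crude
Reagents that add atoms: none
Why: Chemoselective borane reduction converts a free carboxylic acid much faster than an ester, so only the acid arm should become the primary alcohol, and the crude product is silylated at once to forestall δ-lactonisation.

Step 3
Reactants: 3 methyl (3S)-5-hydroxy-3-phenylpentanoate
Product: 4 methyl (3S)-5-(tert-butyldimethylsilyloxy)-3-phenylpentanoate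
Conditions: t-BuMe2SiCl, imidazole, DMF, 0 °C → rt
Reagents that add atoms: tert-butyldimethylsilyl chloride, CC(C)(C)[Si](C)(C)Cl
Why: Standard imidazole-mediated silylation of a primary alcohol gives an ether that tolerates the organolithium, thermal and mildly basic steps that follow.

Step 4
Reactants: 4 methyl (3S)-5-(tert-butyldimethylsilyloxy)-3-phenylpentanoate
Product: 6 methyl (3R)-2,2-dibromo-5-(tert-butyldimethylsilyloxy)-3-phenylpentanoate, via monobromo ester 5 (not isolated)
Conditions: LiN(i-Pr)2 (1.1 equiv), THF, −78 °C, then BrCCl2CCl2Br (1.1 equiv); LiN(SiMe3)2 (1.2 equiv), −78 °C, then BrCCl2CCl2Br (1.2 equiv); cold NH4Cl quench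
Reagents that add atoms: 1,2-dibromo-1,1,2,2-tetrachloroethane, BrC(Cl)(Cl)C(Cl)(Cl)Br
Why: Two successive ester-enolate brominations with a positive-bromine donor should place both bromines on C2, while the C3 stereocentre is not deprotonated under these conditions and keeps its configuration.

Step 5
Reactants: 6 methyl (3R)-2,2-dibromo-5-(tert-butyldimethylsilyloxy)-3-phenylpentanoate
Product: 8 (3R)-5-(tert-butyldimethylsilyloxy)-3-phenyl-1-(triisopropylsilyloxy)pent-1-yne, via lithium ynolate 7 (not isolated)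
Conditions: t-BuLi (4.0 equiv), THF, −78 → 0 °C; i-Pr3SiOTf (2.2 equiv), −78 °C → rt; filtration through Et3N-deactivated silica
Reagents that add atoms: triisopropylsilyl trifluoromethanesulfonate, CC(C)[Si](OS(=O)(=O)C(F)(F)F)(C(C)C)C(C)C
Why: Double bromine–lithium exchange on an α,α-dibromo ester gives an ester dianion that expels methoxide to form the lithium ynolate (the established ynolate synthesis from dibromo esters), and the bulky silyl triflate silylates ynolates on oxygen to give the siloxyalkyne.

Step 6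
Reactants: 8 (3R)-5-(tert-butyldimethylsilyloxy)-3-phenyl-1-(triisopropylsilyloxy)pent-1-yne; 9 3-ethoxycyclobut-2-en-1-one
Product: 14 2-[(1R)-3-(tert-butyldimethylsilyloxy)-1-phenylpropyl]-5-ethoxy-3-(triisopropylsilyloxy)phenol, via ethoxyvinylketene 10 (not isolated), via vinylcyclobutenone 11 (not isolated), via dienylketene 12 (not isolated), via cyclohexadienone 13 (not isolated)
Conditions: 9 (2 equiv, two portions), toluene, 80 °C then 110 °C, sealed tube, argon
Reagents that add atoms: none
Why: Thermal 4π-electrocyclic opening of 9 gives vinylketene 10, whose central ketene carbon is attacked by the nucleophilic chain-bearing carbon of siloxyalkyne 8 in a regioselective [2+2] cycloaddition to give 11; this opens (4π) to dienylketene 12, which closes by 6π-electrocyclisation to dienone 13 and tautomerises to phenol 14. The closest known reaction is the Danheiser benzannulation of 3-substituted cyclobutenones with triisopropylsiloxyalkynes, α-branched ones included, which gives 2,5-disubstituted resorcinol monosilyl ethers. Ring A is the only ring formed, and it is closed as a six-membered carbocycle by the disrotatory 6π-electrocyclisation that makes C8a–C4a after the cycloaddition has made C8a–C8 and C7–C6. No stereocentre is created, and the propargylic one carries no acidic or ionisable group, so it should pass through the neutral thermal cascade unchanged. The step needs regiocontrol in the ketene–alkyne cycloaddition, and the polarisation of the siloxyalkyne (oxygen-bearing carbon electrophilic, chain-bearing carbon nucleophilic) secures it, placing the chain between the ketene-derived free hydroxyl (C8a) and the silyloxy group (C7) with the ethoxy group para to it (C5). The 3-ethoxy group makes 9 a vinylogous ester and may slow its opening, which is why the temperature is raised in stages and 9 is used in excess.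

Step 7
Reactants: 14 2-[(1R)-3-(tert-butyldimethylsilyloxy)-1-phenylpropyl]-5-ethoxy-3-(triisopropylsilyloxy)phenol
Product: 16 3-[(1R)-3-(tert-butyldimethylsilyloxy)-1-phenylpropyl]-6-ethoxy-2-hydroxy-4-(triisopropylsilyloxy)benzaldehyde, via hydroxymethylphenol 15 (not isolated)
Conditions: MgCl2 (3 equiv), Et3N (5 equiv), (CH2O)n (8 equiv), MeCN, reflux
Reagents that add atoms: paraformaldehyde (formaldehyde), C=O
Why: In the Casnati–Skattebøl ortho-formylation the magnesium phenoxide delivers formaldehyde to the only free ortho position (the future C4a) and a second formaldehyde oxidises the benzylic alkoxide by hydride transfer, a reaction that is known to work on 3,5-dialkoxyphenols.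

Step 8
Reactants: 16 3-[(1R)-3-(tert-butyldimethylsilyloxy)-1-phenylpropyl]-6-ethoxy-2-hydroxy-4-(triisopropylsilyloxy)benzaldehyde; 17 1-ethynyl-4-methoxybenzene
Product: 19 (1RS)-1-{3-[(1R)-3-(tert-butyldimethylsilyloxy)-1-phenylpropyl]-6-ethoxy-2-hydroxy-4-(triisopropylsilyloxy)phenyl}-3-(4-methoxyphenyl)prop-2-yn-1-ol, via lithium acetylide 18 (not isolated)
Conditions: 17 (3 equiv), n-BuLi (2.9 equiv), THF, −78 °C; then 16, −78 → 0 °C; NH4Cl; used crude
Reagents that add atoms: none
Why: This is a 1,2-addition of a lithium acetylide to an aldehyde in which the first equivalent only deprotonates the phenol and the excess adds to the chelated formyl group, and the configuration of the new carbinol is irrelevant because it is oxidised in the next step.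

Step 9
Reactants: 19 (1RS)-1-{3-[(1R)-3-(tert-butyldimethylsilyloxy)-1-phenylpropyl]-6-ethoxy-2-hydroxy-4-(triisopropylsilyloxy)phenyl}-3-(4-methoxyphenyl)prop-2-yn-1-ol
Product: 20 1-{3-[(1R)-3-(tert-butyldimethylsilyloxy)-1-phenylpropyl]-6-ethoxy-2-hydroxy-4-(triisopropylsilyloxy)phenyl}-3-(4-methoxyphenyl)prop-2-yn-1-one
Conditions: activated MnO2 (15 equiv), CH2Cl2, rt
Reagents that add atoms: none
Why: Activated MnO2 oxidises benzylic–propargylic alcohols to ynones under neutral conditions that should leave both silyl ethers and the phenol untouched.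

Step 10
Reactants: 20 1-{3-[(1R)-3-(tert-butyldimethylsilyloxy)-1-phenylpropyl]-6-ethoxy-2-hydroxy-4-(triisopropylsilyloxy)phenyl}-3-(4-methoxyphenyl)prop-2-yn-1-one
Product: 21 8-[(1R)-3-(tert-butyldimethylsilyloxy)-1-phenylpropyl]-5-ethoxy-2-(4-methoxyphenyl)-7-(triisopropylsilyloxy)-4H-chromen-4-one
Conditions: 4-(dimethylamino)pyridine (20 mol %), DMF, rt → 40 °C
Reagents that add atoms: none
Why: In this amine-catalysed 6-endo oxa-Michael cyclisation of an o-hydroxyaryl ynone the pyridine adds to the β-carbon and the phenoxide displaces it at the same carbon, which should give the chromen-4-one (ring C of the flavone) and not the 5-exo aurone.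

Step 11
Reactants: 21 8-[(1R)-3-(tert-butyldimethylsilyloxy)-1-phenylpropyl]-5-ethoxy-2-(4-methoxyphenyl)-7-(triisopropylsilyloxy)-4H-chromen-4-one
Product: 22 5-ethoxy-7-hydroxy-8-[(1R)-3-hydroxy-1-phenylpropyl]-2-(4-methoxyphenyl)-4H-chromen-4-one
Conditions: Bu4NF (3 equiv), THF, 0 °C → rt; NH4Cl
Reagents that add atoms: none
Why: Fluoride desilylation cleaves both Si–O bonds, the aryl silyl ether para to the ring-C carbonyl being especially labile, and the alkyl ethers are inert to it.

Step 12
Reactants: 22 5-ethoxy-7-hydroxy-8-[(1R)-3-hydroxy-1-phenylpropyl]-2-(4-methoxyphenyl)-4H-chromen-4-one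
Product: 25 (10R)-5-ethoxy-2-(4-methoxyphenyl)-10-phenyl-9,10-dihydro-4H,8H-pyrano[2,3-f]chromene-4,8-dione, via hydroxy aldehyde 23 (not isolated), via lactol 24 (not isolated)
Conditions: TEMPO (2,2,6,6-tetramethylpiperidin-1-oxyl, 20 mol %), PhI(OAc)2 (2.5 equiv), CH2Cl2, rt
Reagents that add atoms: none
Why: In this oxoammonium-mediated oxidative lactonisation (known for 1,5-diols and for chroman-2-ols) the primary alcohol is oxidised to the aldehyde, the neighbouring 7-hydroxyl traps it as a six-membered lactol, and a second oxidation gives the lactone that masks acid and phenol together.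

Step 13
Reactants: 25 (10R)-5-ethoxy-2-(4-methoxyphenyl)-10-phenyl-9,10-dihydro-4H,8H-pyrano[2,3-f]chromene-4,8-dione
Product: 26 (10R)-5-hydroxy-2-(4-hydroxyphenyl)-10-phenyl-9,10-dihydro-4H,8H-pyrano[2,3-f]chromene-4,8-dione
Conditions: BBr3 (6 equiv), CH2Cl2, −78 → 20 °C; ice-water quench
Reagents that add atoms: none
Why: In this BBr3 ether cleavage chelation to the C4 carbonyl makes the 5-ethoxy group the most labile and the anisole methyl ether follows at room temperature, while dihydrocoumarin lactones tolerate the reagent and the low temperature avoids the Wessely–Moser isomerisation that hot protic acid causes in 8-substituted 5-hydroxyflavones.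

Step 14
Reactants: 26 (10R)-5-hydroxy-2-(4-hydroxyphenyl)-10-phenyl-9,10-dihydro-4H,8H-pyrano[2,3-f]chromene-4,8-dione
Product: 27 (3R)-3-[5,7-dihydroxy-2-(4-hydroxyphenyl)-4-oxo-4H-chromen-8-yl]-3-phenylpropanoic acid
Conditions: LiOH (5 equiv), degassed THF–H2O, 0 °C; then 1 M HCl to pH 3 at 0 °C, immediate extraction (EtOAc), concentration below 30 °C
Reagents that add atoms: water (as aqueous LiOH), O
Why: Saponification of the aryl lactone, an activated ester of the acidic 7-hydroxyl, followed by cold acidification should release the hydroxy acid without relactonisation, and the stereocentre is not acidic under these conditions.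

**Compound list**

1 | 3-phenylglutaric anhydride (4-phenyloxane-2,6-dione) | O=C1CC(CC(=O)O1)c1ccccc1 | starting material
2 | (3S)-5-methoxy-5-oxo-3-phenylpentanoic acid | OC(=O)C[C@H](c1ccccc1)CC(=O)OC | intermediate
3 | methyl (3S)-5-hydroxy-3-phenylpentanoate | OCC[C@H](c1ccccc1)CC(=O)OC | intermediate
4 | methyl (3S)-5-(tert-butyldimethylsilyloxy)-3-phenylpentanoate | CC(C)(C)[Si](C)(C)OCC[C@H](c1ccccc1)CC(=O)OC | intermediate
5 | methyl (3R)-2-bromo-5-(tert-butyldimethylsilyloxy)-3-phenylpentanoate, both C2 epimers | CC(C)(C)[Si](C)(C)OCC[C@H](c1ccccc1)C(Br)C(=O)OC | intermediate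
6 | methyl (3R)-2,2-dibromo-5-(tert-butyldimethylsilyloxy)-3-phenylpentanoate | CC(C)(C)[Si](C)(C)OCC[C@H](c1ccccc1)C(Br)(Br)C(=O)OC | intermediate
7 | lithium (3R)-5-(tert-butyldimethylsilyloxy)-3-phenylpent-1-yn-1-olate | CC(C)(C)[Si](C)(C)OCC[C@H](c1ccccc1)C#C[O-].[Li+] | intermediate
8 | (3R)-5-(tert-butyldimethylsilyloxy)-3-phenyl-1-(triisopropylsilyloxy)pent-1-yne | CC(C)(C)[Si](C)(C)OCC[C@H](c1ccccc1)C#CO[Si](C(C)C)(C(C)C)C(C)C | intermediate
9 | 3-ethoxycyclobut-2-en-1-one | CCOC1=CC(=O)C1 | starting material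
10 | 3-ethoxybuta-1,3-dien-1-one (ethoxyvinylketene) | C=C(OCC)C=C=O | intermediate
11 | 2-[(1R)-3-(tert-butyldimethylsilyloxy)-1-phenylpropyl]-4-(1-ethoxyethenyl)-3-(triisopropylsilyloxy)cyclobut-2-en-1-one, both C4 epimers | CC(C)(C)[Si](C)(C)OCC[C@H](c1ccccc1)C1=C(O[Si](C(C)C)(C(C)C)C(C)C)C(C(=C)OCC)C1=O | intermediate
12 | 2-[(1R)-3-(tert-butyldimethylsilyloxy)-1-phenylpropyl]-5-ethoxy-3-(triisopropylsilyloxy)hexa-1,3,5-trien-1-one, ketene carbon and ethoxyvinyl group cis on the central double bond | CC(C)(C)[Si](C)(C)OCC[C@H](c1ccccc1)C(=C=O)/C(O[Si](C(C)C)(C(C)C)C(C)C)=C\C(=C)OCC | intermediate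
13 | 2-[(1R)-3-(tert-butyldimethylsilyloxy)-1-phenylpropyl]-5-ethoxy-3-(triisopropylsilyloxy)cyclohexa-2,4-dien-1-one | CC(C)(C)[Si](C)(C)OCC[C@H](c1ccccc1)C1=C(O[Si](C(C)C)(C(C)C)C(C)C)C=C(OCC)CC1=O | intermediate
14 | 2-[(1R)-3-(tert-butyldimethylsilyloxy)-1-phenylpropyl]-5-ethoxy-3-(triisopropylsilyloxy)phenol | CC(C)(C)[Si](C)(C)OCC[C@H](c1ccccc1)c1c(O)cc(OCC)cc1O[Si](C(C)C)(C(C)C)C(C)C | intermediate
15 | 2-[(1R)-3-(tert-butyldimethylsilyloxy)-1-phenylpropyl]-5-ethoxy-6-(hydroxymethyl)-3-(triisopropylsilyloxy)phenol (present as its magnesium salt) | CC(C)(C)[Si](C)(C)OCC[C@H](c1ccccc1)c1c(O)c(CO)c(OCC)cc1O[Si](C(C)C)(C(C)C)C(C)C | intermediate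
16 | 3-[(1R)-3-(tert-butyldimethylsilyloxy)-1-phenylpropyl]-6-ethoxy-2-hydroxy-4-(triisopropylsilyloxy)benzaldehyde | CC(C)(C)[Si](C)(C)OCC[C@H](c1ccccc1)c1c(O)c(C=O)c(OCC)cc1O[Si](C(C)C)(C(C)C)C(C)C | intermediate
17 | 1-ethynyl-4-methoxybenzene | C#Cc1ccc(OC)cc1 | starting material
18 | lithium (4-methoxyphenyl)ethynide | [Li]C#Cc1ccc(OC)cc1 | intermediate
19 | (1RS)-1-{3-[(1R)-3-(tert-butyldimethylsilyloxy)-1-phenylpropyl]-6-ethoxy-2-hydroxy-4-(triisopropylsilyloxy)phenyl}-3-(4-methoxyphenyl)prop-2-yn-1-ol | CC(C)(C)[Si](C)(C)OCC[C@H](c1ccccc1)c1c(O)c(C(O)C#Cc2ccc(OC)cc2)c(OCC)cc1O[Si](C(C)C)(C(C)C)C(C)C | intermediate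
20 | 1-{3-[(1R)-3-(tert-butyldimethylsilyloxy)-1-phenylpropyl]-6-ethoxy-2-hydroxy-4-(triisopropylsilyloxy)phenyl}-3-(4-methoxyphenyl)prop-2-yn-1-one | CC(C)(C)[Si](C)(C)OCC[C@H](c1ccccc1)c1c(O)c(C(=O)C#Cc2ccc(OC)cc2)c(OCC)cc1O[Si](C(C)C)(C(C)C)C(C)C | intermediate
21 | 8-[(1R)-3-(tert-butyldimethylsilyloxy)-1-phenylpropyl]-5-ethoxy-2-(4-methoxyphenyl)-7-(triisopropylsilyloxy)-4H-chromen-4-one | CC(C)(C)[Si](C)(C)OCC[C@H](c1ccccc1)c1c(O[Si](C(C)C)(C(C)C)C(C)C)cc(OCC)c2c(=O)cc(-c3ccc(OC)cc3)oc12 | intermediate
22 | 5-ethoxy-7-hydroxy-8-[(1R)-3-hydroxy-1-phenylpropyl]-2-(4-methoxyphenyl)-4H-chromen-4-one | OCC[C@H](c1ccccc1)c1c(O)cc(OCC)c2c(=O)cc(-c3ccc(OC)cc3)oc12 | intermediate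
23 | (3R)-3-[5-ethoxy-7-hydroxy-2-(4-methoxyphenyl)-4-oxo-4H-chromen-8-yl]-3-phenylpropanal | O=CC[C@H](c1ccccc1)c1c(O)cc(OCC)c2c(=O)cc(-c3ccc(OC)cc3)oc12 | intermediate
24 | (10R)-5-ethoxy-8-hydroxy-2-(4-methoxyphenyl)-10-phenyl-9,10-dihydro-4H,8H-pyrano[2,3-f]chromen-4-one, both C8 epimers (lactol on O7/C8 of the flavone) | OC1C[C@H](c2ccccc2)c2c(O1)cc(OCC)c3c(=O)cc(-c4ccc(OC)cc4)oc23 | intermediate
25 | (10R)-5-ethoxy-2-(4-methoxyphenyl)-10-phenyl-9,10-dihydro-4H,8H-pyrano[2,3-f]chromene-4,8-dione (six-membered lactone between the flavone 7-oxygen and the side-chain carboxyl) | O=C1C[C@H](c2ccccc2)c2c(O1)cc(OCC)c3c(=O)cc(-c4ccc(OC)cc4)oc23 | intermediate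
26 | (10R)-5-hydroxy-2-(4-hydroxyphenyl)-10-phenyl-9,10-dihydro-4H,8H-pyrano[2,3-f]chromene-4,8-dione | O=C1C[C@H](c2ccccc2)c2c(O1)cc(O)c3c(=O)cc(-c4ccc(O)cc4)oc23 | intermediate
27 | (3R)-3-[5,7-dihydroxy-2-(4-hydroxyphenyl)-4-oxo-4H-chromen-8-yl]-3-phenylpropanoic acid | O=C(O)C[C@H](c1ccccc1)c1c(O)cc(O)c2c(=O)cc(-c3ccc(O)cc3)oc12 | target

**Summary**

Total step count: 14.
Longest linear sequence: 14 steps, from 3-phenylglutaric anhydride 1 to 27; compounds 9 and 17 are bought.

**Steps most likely to fail**

1. Step 6. The vinylogous-ester character of 9 may retard its electrocyclic opening, so that thermal isomerisation of the siloxyalkyne to a silylketene, or acylation of the new phenol by the ketene, overtakes the cycloaddition. The fallback sets out from 8 and returns at 14; it generates the same vinylketene at room temperature by photochemical Wolff rearrangement instead of thermal ring opening. Ethyl vinyl ether is lithiated (t-BuLi, THF) and acylated with N-methoxy-N-methylacetamide to 3-ethoxybut-3-en-2-one F1. Detrifluoroacetylative diazo transfer (LiN(SiMe3)2, CF3CO2CH2CF3, then MsN3, Et3N) should give 1-diazo-3-ethoxybut-3-en-2-one F2. Irradiation of F2 with 8 in CH2Cl2, followed by brief heating at 80 °C to complete the electrocyclic steps, should give 14.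

2. Step 5. Addition of t-BuLi to the ester carbonyl, or loss of HBr toward the benzylic C3–H, may compete with the two bromine–lithium exchanges; step 4 carries the same elimination risk if base is left in excess. The fallback sets out from 4 and returns at 8; it reaches the ynolate by oxidation of a terminal acetylide and avoids the dibromo ester altogether. Reduction of 4 with i-Bu2AlH (toluene, −78 °C) should give (3S)-5-(tert-butyldimethylsilyloxy)-3-phenylpentanal F3. Nonaflation–elimination (C4F9SO2F, phosphazene base P2-Et, DMF) should convert it through the alkenyl nonaflate into (3S)-5-(tert-butyldimethylsilyloxy)-3-phenylpent-1-yne F4. Deprotonation with LiN(SiMe3)2 and oxidation of the acetylide with LiOOt-Bu should give ynolate 7, which i-Pr3SiOTf silylates to 8.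

3. Step 12. The iodine reagent may oxidise the free 7-hydroxyl ring in competition with the alcohol, or the sequence may stall at the lactol. The fallback sets out from 21 and returns at 25; it oxidises with the phenol still silylated and closes the lactone by dehydration. Camphorsulfonic acid in MeOH–CH2Cl2 at 0 °C should remove only the primary silyl group to give 5-ethoxy-8-[(1R)-3-hydroxy-1-phenylpropyl]-2-(4-methoxyphenyl)-7-(triisopropylsilyloxy)-4H-chromen-4-one F5. TEMPO/PhI(OAc)2 in MeCN–H2O should give (3R)-3-[5-ethoxy-2-(4-methoxyphenyl)-4-oxo-7-(triisopropylsilyloxy)-4H-chromen-8-yl]-3-phenylpropanoic acid F6. Bu4NF should free the phenol to give (3R)-3-[5-ethoxy-7-hydroxy-2-(4-methoxyphenyl)-4-oxo-4H-chromen-8-yl]-3-phenylpropanoic acid F7, and N-(3-dimethylaminopropyl)-N′-ethylcarbodiimide hydrochloride with 4-(dimethylamino)pyridine in CH2Cl2 should close lactone 25.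

**Further compounds**

F1 | step 6 | 3-ethoxybut-3-en-2-one | C=C(OCC)C(C)=O
F2 | step 6 | 1-diazo-3-ethoxybut-3-en-2-one | C=C(OCC)C(=O)C=[N+]=[N-]
F3 | step 5 | (3S)-5-(tert-butyldimethylsilyloxy)-3-phenylpentanal | CC(C)(C)[Si](C)(C)OCC[C@H](c1ccccc1)CC=O
F4 | step 5 | (3S)-5-(tert-butyldimethylsilyloxy)-3-phenylpent-1-yne | CC(C)(C)[Si](C)(C)OCC[C@H](c1ccccc1)C#C
F5 | step 12 | 5-ethoxy-8-[(1R)-3-hydroxy-1-phenylpropyl]-2-(4-methoxyphenyl)-7-(triisopropylsilyloxy)-4H-chromen-4-one | OCC[C@H](c1ccccc1)c1c(O[Si](C(C)C)(C(C)C)C(C)C)cc(OCC)c2c(=O)cc(-c3ccc(OC)cc3)oc12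
F6 | step 12 | (3R)-3-[5-ethoxy-2-(4-methoxyphenyl)-4-oxo-7-(triisopropylsilyloxy)-4H-chromen-8-yl]-3-phenylpropanoic acid | OC(=O)C[C@H](c1ccccc1)c1c(O[Si](C(C)C)(C(C)C)C(C)C)cc(OCC)c2c(=O)cc(-c3ccc(OC)cc3)oc12
F7 | step 12 | (3R)-3-[5-ethoxy-7-hydroxy-2-(4-methoxyphenyl)-4-oxo-4H-chromen-8-yl]-3-phenylpropanoic acid | OC(=O)C[C@H](c1ccccc1)c1c(O)cc(OCC)c2c(=O)cc(-c3ccc(OC)cc3)oc12
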